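**Retrosynthetic overview**
1. 8 ⇐ 7 by hydrolysis of two dimethyl ketals: the cyclohexa-2,5-diene-1,4-dione ring is carried as a 3,3,6,6-tetramethoxycyclohexa-1,4-diene, already at the quinone oxidation level but inert to base and to an anode.
2. 7 ⇐ 4 + 5 in one electrolysis: anodic methoxylation of the dimethoxybenzene ring of 4, then mixed Kolbe (decarboxylative radical–radical) coupling that forms the C4'–C5' bond of the nonadecyl chain from a pentadecyl radical (palmitic acid minus CO2) and a 4-(ring)butyl radical.
3. Enabling feature: C4' and C5' are two unactivated CH2 carbons of like polarity in an unbranched saturated chain, four methylenes from the ring, so each can be the α-carbon of a plain carboxylic acid and then a primary radical; ring carbons C1 and C4 (the two C=O) are the two OMe-bearing carbons of a 1,4-dimethoxybenzene ring, which the anode turns into ketals before any carboxylate is discharged.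
4. 4 ⇐ 3 (ionic hydrogenation of the aryl ketone) ⇐ 1 + 2 (Friedel–Crafts acylation).
5. No ring is formed in the route: the six-membered carbocycle comes intact from 1 and only changes oxidation level (arene → bisketal → quinone).

Key step: step 3

Remark: the target has no stereocentre and no stereogenic double bond, so no step has to control configuration; the side chain is numbered C1' (on the ring) to C19'.

**Step 1**
Reactants: 1 1,4-dimethoxybenzene; 2 glutaric anhydride
Product: 3 5-(2,5-dimethoxyphenyl)-5-oxopentanoic acid
Conditions: AlCl3 (2.2 equiv), CH2Cl2/MeNO2, 0 °C → rt; then ice/aq. HCl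
Reagents that add atoms: none
Why: Friedel–Crafts acylation, in which the AlCl3-activated anhydride attacks the electron-rich ring, whose four free positions are equivalent, and the new acyl group deactivates the ring against a second acylation.

**Step 2**
Reactants: 3 5-(2,5-dimethoxyphenyl)-5-oxopentanoic acid
Product: 4 5-(2,5-dimethoxyphenyl)pentanoic acid
Conditions: Et3SiH (3 equiv), TFA, rt → 50 °C
Reagents that add atoms: none
Why: Ionic hydrogenation, in which the protonated aryl ketone and then the benzylic cation (stabilised by the ortho-methoxy group) each accept hydride from the silane, while the carboxylic acid and the aryl methyl ethers are inert.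

**Step 3**
Reactants: 4 5-(2,5-dimethoxyphenyl)pentanoic acid; 5 palmitic acid (hexadecanoic acid)
Product: 7 3,3,6,6-tetramethoxy-1-nonadecylcyclohexa-1,4-diene, via bisketal sodium carboxylate 6 (not isolated)
Conditions: (i) NaOMe (1.5 equiv), MeOH, Pt anode, stainless-steel cathode, undivided cell, low current density, 0 °C, ca. 2.5 F/mol; (ii) 5 (6 equiv) added to the same cell, 45 °C, ca. 0.25 A/cm2 at Pt, until the electrolyte turns alkaline; basic work-up
Reagents that add atoms: methanol (solvent, in equilibrium with methoxide), CO
Why: In stage (i) the electron-rich 1,4-dimethoxyarene ring of 4 is oxidised at low anode potential (two electrons, addition of methanol/methoxide at the two OMe-bearing ring carbons) to the quinone bis(dimethyl ketal) 6, while the side-chain carboxylate is not discharged in strongly basic methanol at low current density (anodic methoxylation of hydroquinone dimethyl ethers). In stage (ii) the added palmitic acid brings the electrolyte to the partly neutralised, weakly acidic state of a Kolbe electrolysis, both carboxylates are discharged at high current density on platinum to acyloxy radicals that lose CO2, and the primary pentadecyl radical and the primary 4-(tetramethoxycyclohexadienyl)butyl radical combine at the electrode surface to the CH2–CH2 bond (mixed Kolbe heterocoupling is the closest known reaction type). No ring is closed and no stereocentre is formed. The step needs cross- over homo-coupling, which is statistical and is secured by the sixfold excess of cheap palmitic acid (its homodimer triacontane is inert, apolar and removable), and it needs coupling to outrun 5-exo/6-endo attack of the butyl radical on the ring double bond, which the high stationary radical concentration at the anode and the hindered, trisubstituted, ketal-flanked alkene should secure. The ring is safe at the Kolbe potential because it has already been taken to the non-oxidisable, base- and methanol-stable bisketal level, and two-electron over-oxidation to cations is disfavoured for primary radicals on smooth platinum.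

**Step 4**
Reactants: 7 3,3,6,6-tetramethoxy-1-nonadecylcyclohexa-1,4-diene
Product: 8 2-nonadecylcyclohexa-2,5-diene-1,4-dione (2-nonadecyl-1,4-benzoquinone)
Conditions: 1 M aq. H2SO4, THF, rt, protected from light
Reagents that add atoms: water, O
Why: Acid-catalysed ketal hydrolysis, in which both dimethyl ketals ionise to oxocarbenium ions that take up water and lose methanol, and the non-nucleophilic acid leaves the quinone and the saturated chain untouched.

**Compound list**
1 | 1,4-dimethoxybenzene | COc1ccc(OC)cc1 | starting material
2 | glutaric anhydride (oxane-2,6-dione) | O=C1CCCC(=O)O1 | starting material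
3 | 5-(2,5-dimethoxyphenyl)-5-oxopentanoic acid | COc1ccc(OC)c(c1)C(=O)CCCC(=O)O | intermediate
4 | 5-(2,5-dimethoxyphenyl)pentanoic acid | COc1ccc(OC)c(CCCCC(=O)O)c1 | intermediate
5 | palmitic acid (hexadecanoic acid) | CCCCCCCCCCCCCCCC(=O)O | starting material
6 | sodium 5-(3,3,6,6-tetramethoxycyclohexa-1,4-dien-1-yl)pentanoate (formed in the cell, not isolated) | [Na+].[O-]C(=O)CCCCC1=CC(OC)(OC)C=CC1(OC)OC | intermediate
7 | 3,3,6,6-tetramethoxy-1-nonadecylcyclohexa-1,4-diene | CCCCCCCCCCCCCCCCCCCC1=CC(OC)(OC)C=CC1(OC)OC | intermediate
8 | 2-nonadecylcyclohexa-2,5-diene-1,4-dione | CCCCCCCCCCCCCCCCCCCC1=CC(=O)C=CC1=O | target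

**Totals**
Total step count: 4. Longest linear sequence: 4 steps (1 → 3 → 4 → 7 → 8); palmitic acid 5 enters at step 3.

**Steps most likely to fail**

Step 3. The radical pair may fail to cross-couple cleanly: homo-coupling of the excess partner may dominate, the butyl radical may cyclise onto the ring double bond, radicals may be over-oxidised to cations (methyl ethers, alkenes), the anode may be passivated by precipitating hydrocarbon, or a ketal may be lost if water enters. The fallback sets out from 4 and comes back to the route at 8, forming the same CH2–CH2 bond by nickel catalysis on the aromatic oxidation level. Acid 4 would be esterified with N-hydroxyphthalimide (DIC, cat. DMAP, CH2Cl2) to the redox-active ester 1,3-dioxoisoindolin-2-yl 5-(2,5-dimethoxyphenyl)pentanoate F1. Decarboxylative alkyl–alkyl coupling of this ester (NiCl2·glyme, 4,4'-di-tert-butyl-2,2'-bipyridine, THF/DMF, rt) with dipentadecylzinc F2, prepared from commercial pentadecylmagnesium bromide solution and ZnCl2, should give 1,4-dimethoxy-2-nonadecylbenzene F3. Oxidative demethylation with ceric ammonium nitrate (MeCN/H2O, 0 °C) should then give 8.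

Step 1. The aluminium chloride may cleave the methyl ether ortho to the new ketone through chelation, and over-reaction or tar formation may lower the return. The fallback sets out from 1 and comes back at 3, replacing electrophilic substitution by directed ortho-metalation. Compound 1 would be lithiated (n-BuLi, TMEDA, Et2O, 0 °C → rt) to (2,5-dimethoxyphenyl)lithium F4, which would be added inversely to an excess of anhydride 2 in THF at −78 °C; acidic work-up should give 3.

Step 4. Hydrolysis may stall after the first ketal, and forcing acid may degrade the quinone. The fallback sets out from 7 and comes back at 8, replacing the second hydrolysis by a redox unmasking. Mild hydrolysis (1% aq. AcOH, acetone, rt) should give the monoketal, expected mainly as 4,4-dimethoxy-3-nonadecylcyclohexa-2,5-dien-1-one F5; the regioisomer would converge on the same quinone. Reductive aromatisation (Zn, AcOH, rt) should give 4-methoxy-3-nonadecylphenol F6. Oxidative demethylation with PhI(OAc)2 (MeCN/H2O, 0 °C) should give 8.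

**Further compounds**
F1 | step 3 | 1,3-dioxoisoindolin-2-yl 5-(2,5-dimethoxyphenyl)pentanoate | COc1ccc(OC)c(CCCCC(=O)ON2C(=O)c3ccccc3C2=O)c1
F2 | step 3 | dipentadecylzinc | CCCCCCCCCCCCCCC[Zn]CCCCCCCCCCCCCCC
F3 | step 3 | 1,4-dimethoxy-2-nonadecylbenzene | CCCCCCCCCCCCCCCCCCCc1cc(OC)ccc1OC
F4 | step 1 | (2,5-dimethoxyphenyl)lithium | [Li]c1cc(OC)ccc1OC
F5 | step 4 | 4,4-dimethoxy-3-nonadecylcyclohexa-2,5-dien-1-one | CCCCCCCCCCCCCCCCCCCC1=CC(=O)C=CC1(OC)OC
F6 | step 4 | 4-methoxy-3-nonadecylphenol | CCCCCCCCCCCCCCCCCCCc1cc(O)ccc1OC
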